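**Plan**

1. Retrosynthesis: the target is cut (a) at the lactone C3–CH2 bond to ring A (enolate alkylation), (b) at the lactone C3–C4 bond (carbene C–H insertion of a 3-arylpropyl diazoacetate), (c) at C7–C8 of the open 1,3-diol on ring A (anti aldol), and (d) at C2–C3 of the dihydrobenzofuran on ring B.
2. Enabling feature: C2 of the dihydrobenzofuran is an O1–CH(aryl) carbon, i.e. the CH2 of an aryl guaiacylmethyl ether, and C3 sits on C3a of ring B and carries a carboxyl-level carbon (the later CH2OH). A rhodium carbene at C3 therefore lies 1,5 to a doubly activated C–H bond and closes ring O1–C2–C3–C3a–C7a while setting C2 and C3.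
3. Forward order: both arenes get their two-carbon arm by aromatic Claisen rearrangement and alkene cleavage. On the ring B side the dihydrobenzofuran is closed first, then the γ-lactone by a second carbene C–H insertion. The ring A benzylic bromide carrying the silylated diol is then attached and all six silyl ethers are removed.
4. Stereochemistry: C2 from a chiral dirhodium carboxylate (C3 then epimerised to trans); lactone C4 from a chiral dirhodium carboxamidate; lactone C3 trans by substrate control in the alkylation; the (1S,2S) diol from an oxazolidinone auxiliary.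

Key step: step 11

Assumption: Rh2(R-PTTL)4, Rh2(4R-MPPIM)4 and the (S)-4-benzyloxazolidinone are taken to show here the facial sense known for their parent substrates; the mirror-image catalyst or auxiliary would be used if a sense proved reversed.

Abbreviations in names: TBS = tert-butyldimethylsilyl, TIPS = triisopropylsilyl, TMS = trimethylsilyl.

**Guaiacyl building blocks**

Step 1
Reactants: 1 vanillin
Product: 2 3-methoxy-4-(TIPS-oxy)benzaldehyde
Conditions: TIPSCl, imidazole, DMF, rt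
Reagents that add atoms: triisopropylsilyl chloride, CC(C)[Si](Cl)(C(C)C)C(C)C
Why: Imidazole-mediated phenol silylation gives an aryl TIPS ether that should survive the carbonate, amidine and amide bases used later.

Step 2
Reactants: 2 3-methoxy-4-(TIPS-oxy)benzaldehyde
Product: 3 [3-methoxy-4-(TIPS-oxy)phenyl]methanol
Conditions: NaBH4, MeOH/THF, 0 °C
Reagents that add atoms: none
Why: Borohydride reduction of the aryl aldehyde to the benzylic alcohol leaves the aryl silyl ether untouched.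

Step 3
Reactants: 3 [3-methoxy-4-(TIPS-oxy)phenyl]methanol
Product: 4 3-methoxy-4-(TIPS-oxy)benzyl bromide
Conditions: CBr4, PPh3, CH2Cl2, 0 °C; used at once
Reagents that add atoms: carbon tetrabromide, BrC(Br)(Br)Br
Why: The Appel reaction converts the benzylic alcohol to the bromide under neutral conditions that spare the silyl ether.

**Ring B side: dihydrobenzofuran, then lactone**

Step 4
Reactants: 5 dihydroconiferyl alcohol, 3-(4-hydroxy-3-methoxyphenyl)propan-1-ol; 6 allyl bromide
Product: 7 3-[4-(allyloxy)-3-methoxyphenyl]propan-1-ol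
Conditions: K2CO3, acetone, reflux
Reagents that add atoms: none
Why: Williamson etherification, in which carbonate deprotonates only the phenol so the primary alcohol is not alkylated.

Step 5
Reactants: 7 3-[4-(allyloxy)-3-methoxyphenyl]propan-1-ol
Product: 8 3-(3-allyl-4-hydroxy-5-methoxyphenyl)propan-1-ol
Conditions: N,N-diethylaniline, 200 °C, sealed tube
Reagents that add atoms: none
Why: The aromatic Claisen rearrangement delivers the allyl group to the only free ortho carbon, since the other ortho carbon bears OMe and the para carbon is substituted.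

Step 6
Reactants: 8 3-(3-allyl-4-hydroxy-5-methoxyphenyl)propan-1-ol; 4 3-methoxy-4-(TIPS-oxy)benzyl bromide
Product: 9 3-{3-allyl-5-methoxy-4-[3-methoxy-4-(TIPS-oxy)benzyloxy]phenyl}propan-1-ol
Conditions: K2CO3, DMF, rt
Reagents that add atoms: none
Why: Williamson etherification of the phenoxide installs the O–CH2–aryl group whose CH2 becomes C2 in step 11.

Step 7
Reactants: 9 3-{3-allyl-5-methoxy-4-[3-methoxy-4-(TIPS-oxy)benzyloxy]phenyl}propan-1-ol
Product: 10 TBS ether of 9 at the primary alcohol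
Conditions: TBSCl, imidazole, CH2Cl2, rt
Reagents that add atoms: tert-butyldimethylsilyl chloride, CC(C)(C)[Si](C)(C)Cl
Why: Silylation masks the primary O–H, which would otherwise intercept the carbene of step 11 by O–H insertion.

Step 8
Reactants: 10 TBS ether of 9
Product: 12 2-{5-[3-(TBS-oxy)propyl]-3-methoxy-2-[3-methoxy-4-(TIPS-oxy)benzyloxy]phenyl}acetic acid, via arylacetaldehyde 11 (not isolated)
Conditions: O3 (stopped at consumption of alkene), MeCN/H2O, 0 °C; then aq. NaClO2, NaH2PO4, rt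
Reagents that add atoms: ozone, [O-][O+]=O; water, O; sodium chlorite, [Na+].[O-]Cl=O
Why: Ozonolysis in aqueous acetonitrile gives the aldehyde directly because water traps the carbonyl oxide, and chlorite (Pinnick-type oxidation, with the hydrogen peroxide formed as hypochlorite scavenger) takes it to the acid in the same pot, the terminal alkene reacting with ozone much faster than the alkoxyarenes.

Step 9
Reactants: 12 arylacetic acid
Product: 13 methyl 2-{5-[3-(TBS-oxy)propyl]-3-methoxy-2-[3-methoxy-4-(TIPS-oxy)benzyloxy]phenyl}acetate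
Conditions: MeI, KHCO3, DMF, rt
Reagents that add atoms: iodomethane, CI
Why: Carboxylate O-alkylation gives the methyl ester under conditions too weakly basic to touch the silyl ethers.

Step 10
Reactants: 13 methyl arylacetate
Product: 14 methyl 2-diazo-2-{5-[3-(TBS-oxy)propyl]-3-methoxy-2-[3-methoxy-4-(TIPS-oxy)benzyloxy]phenyl}acetate
Conditions: p-ABSA, DBU, MeCN, 0 °C to rt
Reagents that add atoms: 4-acetamidobenzenesulfonyl azide, CC(=O)Nc1ccc(cc1)S(=O)(=O)N=[N+]=[N-]
Why: Regitz diazo transfer to the arylacetate enolate gives the donor/acceptor diazo ester.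

Step 11
Reactants: 14 methyl aryldiazoacetate
Product: 15 methyl (2S,3R)-5-[3-(TBS-oxy)propyl]-7-methoxy-2-[3-methoxy-4-(TIPS-oxy)phenyl]-2,3-dihydrobenzofuran-3-carboxylate (2,3-cis)
Conditions: Rh2(R-PTTL)4 (dirhodium tetrakis[N-phthaloyl-(R)-tert-leucinate], 1 mol %), toluene, −60 °C
Reagents that add atoms: none
Why: The dirhodium tetracarboxylate expels N2 from the aryl diazoacetate to give a rhodium-bound donor/acceptor carbene at the future C3, whose electrophilic carbon inserts into one of the two enantiotopic O–CH2–aryl hydrogens through a concerted, hydride-transfer-like three-centre transition state, forming the C2–C3 bond. The closest known reaction type is the enantioselective intramolecular 1,5 C–H insertion of ortho-benzyloxy aryldiazoacetates to cis-2-aryl-2,3-dihydrobenzofuran-3-carboxylates under N-phthaloyl amino acid dirhodium catalysts. The one ring closed is the five-membered O1–C2–C3–C3a–C7a ring, by 1,5 insertion across the aryl ether tether. C2 (S) is set by the catalyst, which selects between the enantiotopic benzylic hydrogens, and C3 arises cis to it (3R) from the compact insertion transition state, a relationship that step 12 turns into trans. The step needs site selectivity for this C–H bond over oxonium ylide formation with benzyl shift, carbene dimerisation and insertion elsewhere; the bond is activated by O1 and the electron-rich aryl group, is the only one reached through a five-membered transition state, is turned toward the carbene by the flanking 7-methoxy group, and the low temperature and the absence of O–H bonds suppress the alternatives.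

Step 12
Reactants: 15 cis ester
Product: 16 methyl (2S,3S)-5-[3-(TBS-oxy)propyl]-7-methoxy-2-[3-methoxy-4-(TIPS-oxy)phenyl]-2,3-dihydrobenzofuran-3-carboxylate (2,3-trans)
Conditions: DBU, toluene, 60 °C
Reagents that add atoms: none
Why: Thermodynamic epimerisation at C3 through the ester enolate places the ester trans to the C2 aryl group, while C2 stays intact because β-elimination of the ring oxygen would need the C2–O1 bond to align with the exocyclic enolate π system, which the five-membered ring prevents.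

Step 13
Reactants: 16 trans ester
Product: 17 {(2S,3R)-5-[3-(TBS-oxy)propyl]-7-methoxy-2-[3-methoxy-4-(TIPS-oxy)phenyl]-2,3-dihydrobenzofuran-3-yl}methanol
Conditions: i-Bu2AlH, CH2Cl2, −78 to 0 °C; Rochelle salt work-up
Reagents that add atoms: none
Why: Hydride reduction of the ester gives the 3-hydroxymethyl group without touching either stereocentre (the descriptor at C3 changes only by priority).

Step 14
Reactants: 17 primary alcohol
Product: 18 TIPS ether of 17 at the 3-hydroxymethyl group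
Conditions: TIPSCl, imidazole, DMF, rt
Reagents that add atoms: triisopropylsilyl chloride, CC(C)[Si](Cl)(C(C)C)C(C)C
Why: A primary TIPS ether is much more stable to acid than the primary TBS ether on the propyl chain, which allows step 15.

Step 15
Reactants: 18 TIPS ether
Product: 19 3-{(2S,3R)-7-methoxy-2-[3-methoxy-4-(TIPS-oxy)phenyl]-3-(TIPS-oxymethyl)-2,3-dihydrobenzofuran-5-yl}propan-1-ol
Conditions: PPTS, EtOH, 45 °C
Reagents that add atoms: none
Why: Mild acidic ethanolysis removes the primary TBS ether selectively, primary and aryl TIPS ethers being far slower to cleave.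

Step 16
Reactants: 19 propanol; 20 glyoxylic acid chloride p-toluenesulfonylhydrazone
Product: 22 3-{(2S,3R)-7-methoxy-2-[3-methoxy-4-(TIPS-oxy)phenyl]-3-(TIPS-oxymethyl)-2,3-dihydrobenzofuran-5-yl}propyl diazoacetate, via tosylhydrazone ester 21 (not isolated)
Conditions: PhNMe2, CH2Cl2, 0 °C; then Et3N, 0 °C to rt
Reagents that add atoms: none
Why: Acylation of the alcohol by the acid chloride followed by base-induced loss of sulfinate from the tosylhydrazone (Bamford–Stevens-type fragmentation) gives the diazoacetate in one flask.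

Step 17
Reactants: 22 diazoacetate
Product: 23 (4R)-4-{[(2S,3R)-7-methoxy-2-[3-methoxy-4-(TIPS-oxy)phenyl]-3-(TIPS-oxymethyl)-2,3-dihydrobenzofuran-5-yl]methyl}dihydrofuran-2(3H)-one
Conditions: Rh2(4R-MPPIM)4 (dirhodium tetrakis[methyl 1-(3-phenylpropanoyl)-2-oxoimidazolidine-4(R)-carboxylate], 1 mol %), CH2Cl2, reflux, slow addition of 22
Reagents that add atoms: none
Why: The acceptor carbene on the chiral dirhodium carboxamidate inserts into a C–H bond of the carbon β to the ester oxygen (1,5 insertion, the known enantioselective route to β-benzyl-γ-butyrolactones), the catalyst choosing between the diastereotopic hydrogens to set C4 as R.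

**Ring A side: benzylic bromide with the open diol**

Step 18
Reactants: 24 methyl vanillate; 6 allyl bromide
Product: 25 methyl 4-(allyloxy)-3-methoxybenzoate
Conditions: K2CO3, DMF, rt
Reagents that add atoms: none
Why: Williamson etherification of the phenol.

Step 19
Reactants: 25 methyl 4-(allyloxy)-3-methoxybenzoate
Product: 26 methyl 3-allyl-4-hydroxy-5-methoxybenzoate
Conditions: N,N-diethylaniline, 200 °C, sealed tube
Reagents that add atoms: none
Why: The aromatic Claisen rearrangement moves the allyl group to the single free ortho carbon.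

Step 20
Reactants: 26 methyl 3-allyl-4-hydroxy-5-methoxybenzoate
Product: 27 methyl 3-allyl-4-(TBS-oxy)-5-methoxybenzoate
Conditions: TBSCl, imidazole, DMF, 50 °C
Reagents that add atoms: tert-butyldimethylsilyl chloride, CC(C)(C)[Si](C)(C)Cl
Why: Silylation of the hindered phenol gives an ortho,ortho-shielded aryl TBS ether, small enough not to block the later aldol next to it.

Step 21
Reactants: 27 methyl 3-allyl-4-(TBS-oxy)-5-methoxybenzoate
Product: 29 2-[2-(TBS-oxy)-3-methoxy-5-(methoxycarbonyl)phenyl]acetic acid, via arylacetaldehyde 28 (not isolated)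
Conditions: O3, MeCN/H2O, 0 °C; then aq. NaClO2, NaH2PO4, rt
Reagents that add atoms: ozone, [O-][O+]=O; water, O; sodium chlorite, [Na+].[O-]Cl=O
Why: Same one-pot ozonolysis and chlorite oxidation as in step 8, here on an arene made less ozone-sensitive by the ester group.

Step 22
Reactants: 29 arylacetic acid; 30 (S)-4-benzyloxazolidin-2-one
Product: 32 methyl 3-{2-[(4S)-4-benzyl-2-oxooxazolidin-3-yl]-2-oxoethyl}-4-(TBS-oxy)-5-methoxybenzoate, via mixed pivalic anhydride 31 (not isolated)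
Conditions: PivCl, Et3N, THF, −20 °C; then LiCl, 30, rt
Reagents that add atoms: pivaloyl chloride, CC(C)(C)C(Cl)=O (its atoms stay only in 31)
Why: Mixed-anhydride activation followed by LiCl-assisted N-acylation attaches the auxiliary without strong base, sparing the aryl ester and the aryl silyl ether.

Step 23
Reactants: 32 N-arylacetyl oxazolidinone; 2 3-methoxy-4-(TIPS-oxy)benzaldehyde
Product: 33 methyl 3-{(2R,3S)-1-[(4S)-4-benzyl-2-oxooxazolidin-3-yl]-3-[3-methoxy-4-(TIPS-oxy)phenyl]-1-oxo-3-(TMS-oxy)propan-2-yl}-4-(TBS-oxy)-5-methoxybenzoate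
Conditions: MgCl2 (0.2 equiv), NaSbF6 (0.3 equiv), Et3N, TMSCl, EtOAc, rt; filtration through Et3N-deactivated silica
Reagents that add atoms: chlorotrimethylsilane, C[Si](C)(C)Cl
Why: Magnesium-halide-catalysed anti aldol addition of an N-acyloxazolidinone, in which the chelated Z-enolate adds to the aromatic aldehyde through a boat-like transition state on the face opposite the benzyl group (setting C8, 2R here, and C7, 3S here, anti) and TMSCl traps the aldolate, which turns over the magnesium and blocks retro-aldol.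

Step 24
Reactants: 33 silylated aldol adduct
Product: 35 methyl 3-{(1S,2S)-1,3-dihydroxy-1-[3-methoxy-4-(TIPS-oxy)phenyl]propan-2-yl}-4-(TBS-oxy)-5-methoxybenzoate, via primary alcohol trimethylsilyl ether 34 (not isolated)
Conditions: LiBH4, MeOH (1.5 equiv), THF, 0 °C; then aq. citric acid, MeOH, rt
Reagents that add atoms: none
Why: Borohydride cleaves the activated imide carbonyl reductively to the primary alcohol much faster than it attacks the electron-rich aryl ester, and mild acid then removes the TMS group without ionising the benzylic position.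

Step 25
Reactants: 35 diol
Product: 36 methyl 3-{(1S,2S)-1,3-bis(TBS-oxy)-1-[3-methoxy-4-(TIPS-oxy)phenyl]propan-2-yl}-4-(TBS-oxy)-5-methoxybenzoate
Conditions: TBSOTf (excess), 2,6-lutidine, CH2Cl2, −78 to 0 °C
Reagents that add atoms: tert-butyldimethylsilyl triflate, CC(C)(C)[Si](C)(C)OS(=O)(=O)C(F)(F)F
Why: Exhaustive silylation protects both alcohols, and because the ring A phenol also carries TBS, any aryl-to-alkyl silyl migration during step 24 leads to the same product.

Step 26
Reactants: 36 aryl methyl ester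
Product: 37 {3-[(1S,2S)-1,3-bis(TBS-oxy)-1-[3-methoxy-4-(TIPS-oxy)phenyl]propan-2-yl]-4-(TBS-oxy)-5-methoxyphenyl}methanol
Conditions: i-Bu2AlH, CH2Cl2, −78 °C; Rochelle salt work-up
Reagents that add atoms: none
Why: Hydride reduction of the benzoate ester to the benzylic alcohol, silyl ethers being inert.

Step 27
Reactants: 37 benzylic alcohol
Product: 38 3-[(1S,2S)-1,3-bis(TBS-oxy)-1-[3-methoxy-4-(TIPS-oxy)phenyl]propan-2-yl]-4-(TBS-oxy)-5-methoxybenzyl bromide
Conditions: CBr4, PPh3, CH2Cl2, 0 °C; used at once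
Reagents that add atoms: carbon tetrabromide, BrC(Br)(Br)Br
Why: Appel bromination of the primary benzylic alcohol under neutral conditions.

**Union and deprotection**

Step 28
Reactants: 23 β-substituted γ-butyrolactone; 38 benzylic bromide
Product: 39 (3R,4R)-3-{3-[(1S,2S)-1,3-bis(TBS-oxy)-1-[3-methoxy-4-(TIPS-oxy)phenyl]propan-2-yl]-4-(TBS-oxy)-5-methoxybenzyl}-4-{[(2S,3R)-7-methoxy-2-[3-methoxy-4-(TIPS-oxy)phenyl]-3-(TIPS-oxymethyl)-2,3-dihydrobenzofuran-5-yl]methyl}dihydrofuran-2(3H)-one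
Conditions: LiN(SiMe3)2, THF, −78 °C; then 38, DMPU, −78 to −40 °C
Reagents that add atoms: none
Why: The lithium enolate of the lactone is alkylated by the benzylic bromide on the face anti to the C4 substituent (substrate control, the standard entry to trans-dibenzylbutyrolactones), setting C3 as R.

Step 29
Reactants: 39 hexasilyl ether
Product: 40 CNP0186558.2, (3R,4R)-3-{3-[(1S,2S)-1,3-dihydroxy-1-(4-hydroxy-3-methoxyphenyl)propan-2-yl]-4-hydroxy-5-methoxybenzyl}-4-{[(2S,3R)-2-(4-hydroxy-3-methoxyphenyl)-3-(hydroxymethyl)-7-methoxy-2,3-dihydrobenzofuran-5-yl]methyl}dihydrofuran-2(3H)-one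
Conditions: Bu4NF, AcOH (1:1, excess), THF, 0 °C to rt
Reagents that add atoms: none
Why: Fluoride cleaves the three aryl and three alkyl silyl ethers, and acetic acid keeps the phenols protonated so that quinone methide formation, opening of the dihydrobenzofuran and epimerisation of the lactone should not intervene.

**Compound list**

1 | vanillin | COc1cc(C=O)ccc1O | starting material
2 | 3-methoxy-4-(TIPS-oxy)benzaldehyde | COc1cc(C=O)ccc1O[Si](C(C)C)(C(C)C)C(C)C | intermediate
3 | [3-methoxy-4-(TIPS-oxy)phenyl]methanol | COc1cc(CO)ccc1O[Si](C(C)C)(C(C)C)C(C)C | intermediate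
4 | 3-methoxy-4-(TIPS-oxy)benzyl bromide | COc1cc(CBr)ccc1O[Si](C(C)C)(C(C)C)C(C)C | intermediate
5 | dihydroconiferyl alcohol | COc1cc(CCCO)ccc1O | starting material
6 | allyl bromide | C=CCBr | starting material
7 | 3-[4-(allyloxy)-3-methoxyphenyl]propan-1-ol | COc1cc(CCCO)ccc1OCC=C | intermediate
8 | 3-(3-allyl-4-hydroxy-5-methoxyphenyl)propan-1-ol | COc1cc(CCCO)cc(CC=C)c1O | intermediate
9 | 3-{3-allyl-5-methoxy-4-[3-methoxy-4-(TIPS-oxy)benzyloxy]phenyl}propan-1-ol | COc1cc(CCCO)cc(CC=C)c1OCc1ccc(O[Si](C(C)C)(C(C)C)C(C)C)c(OC)c1 | intermediate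
10 | TBS ether of 9 | COc1cc(CCCO[Si](C)(C)C(C)(C)C)cc(CC=C)c1OCc1ccc(O[Si](C(C)C)(C(C)C)C(C)C)c(OC)c1 | intermediate
11 | arylacetaldehyde from 10 | COc1cc(CCCO[Si](C)(C)C(C)(C)C)cc(CC=O)c1OCc1ccc(O[Si](C(C)C)(C(C)C)C(C)C)c(OC)c1 | intermediate
12 | 2-{5-[3-(TBS-oxy)propyl]-3-methoxy-2-[3-methoxy-4-(TIPS-oxy)benzyloxy]phenyl}acetic acid | COc1cc(CCCO[Si](C)(C)C(C)(C)C)cc(CC(=O)O)c1OCc1ccc(O[Si](C(C)C)(C(C)C)C(C)C)c(OC)c1 | intermediate
13 | methyl ester of 12 | COc1cc(CCCO[Si](C)(C)C(C)(C)C)cc(CC(=O)OC)c1OCc1ccc(O[Si](C(C)C)(C(C)C)C(C)C)c(OC)c1 | intermediate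
14 | methyl 2-diazo-2-arylacetate from 13 | COc1cc(CCCO[Si](C)(C)C(C)(C)C)cc(C(=[N+]=[N-])C(=O)OC)c1OCc1ccc(O[Si](C(C)C)(C(C)C)C(C)C)c(OC)c1 | intermediate
15 | methyl (2S,3R)-cis-dihydrobenzofuran-3-carboxylate | CC(C)(C)[Si](C)(C)OCCCc1cc(OC)c2c(c1)[C@@H](C(=O)OC)[C@@H](c1ccc(O[Si](C(C)C)(C(C)C)C(C)C)c(OC)c1)O2 | intermediate
16 | methyl (2S,3S)-trans-dihydrobenzofuran-3-carboxylate | CC(C)(C)[Si](C)(C)OCCCc1cc(OC)c2c(c1)[C@H](C(=O)OC)[C@@H](c1ccc(O[Si](C(C)C)(C(C)C)C(C)C)c(OC)c1)O2 | intermediate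
17 | (2S,3R)-3-hydroxymethyl dihydrobenzofuran | CC(C)(C)[Si](C)(C)OCCCc1cc(OC)c2c(c1)[C@H](CO)[C@@H](c1ccc(O[Si](C(C)C)(C(C)C)C(C)C)c(OC)c1)O2 | intermediate
18 | TIPS ether of 17 | CC(C)(C)[Si](C)(C)OCCCc1cc(OC)c2c(c1)[C@H](CO[Si](C(C)C)(C(C)C)C(C)C)[C@@H](c1ccc(O[Si](C(C)C)(C(C)C)C(C)C)c(OC)c1)O2 | intermediate
19 | 3-{(2S,3R)-dihydrobenzofuran-5-yl}propan-1-ol, bis-TIPS | OCCCc1cc(OC)c2c(c1)[C@H](CO[Si](C(C)C)(C(C)C)C(C)C)[C@@H](c1ccc(O[Si](C(C)C)(C(C)C)C(C)C)c(OC)c1)O2 | intermediate
20 | glyoxylic acid chloride p-toluenesulfonylhydrazone | Cc1ccc(cc1)S(=O)(=O)NN=CC(Cl)=O | starting material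
21 | glyoxylate tosylhydrazone ester of 19 | Cc1ccc(cc1)S(=O)(=O)NN=CC(=O)OCCCc1cc(OC)c2c(c1)[C@H](CO[Si](C(C)C)(C(C)C)C(C)C)[C@@H](c1ccc(O[Si](C(C)C)(C(C)C)C(C)C)c(OC)c1)O2 | intermediate
22 | diazoacetate of 19 | [N-]=[N+]=CC(=O)OCCCc1cc(OC)c2c(c1)[C@H](CO[Si](C(C)C)(C(C)C)C(C)C)[C@@H](c1ccc(O[Si](C(C)C)(C(C)C)C(C)C)c(OC)c1)O2 | intermediate
23 | (4R)-4-(dihydrobenzofuran-5-ylmethyl)dihydrofuran-2(3H)-one | O=C1C[C@@H](Cc2cc(OC)c3c(c2)[C@H](CO[Si](C(C)C)(C(C)C)C(C)C)[C@@H](c2ccc(O[Si](C(C)C)(C(C)C)C(C)C)c(OC)c2)O3)CO1 | intermediate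
24 | methyl vanillate | COC(=O)c1ccc(O)c(OC)c1 | starting material
25 | methyl 4-(allyloxy)-3-methoxybenzoate | COC(=O)c1ccc(OCC=C)c(OC)c1 | intermediate
26 | methyl 3-allyl-4-hydroxy-5-methoxybenzoate | COC(=O)c1cc(CC=C)c(O)c(OC)c1 | intermediate
27 | methyl 3-allyl-4-(TBS-oxy)-5-methoxybenzoate | COC(=O)c1cc(CC=C)c(O[Si](C)(C)C(C)(C)C)c(OC)c1 | intermediate
28 | methyl 4-(TBS-oxy)-3-methoxy-5-(2-oxoethyl)benzoate | COC(=O)c1cc(CC=O)c(O[Si](C)(C)C(C)(C)C)c(OC)c1 | intermediate
29 | 2-[2-(TBS-oxy)-3-methoxy-5-(methoxycarbonyl)phenyl]acetic acid | COC(=O)c1cc(CC(=O)O)c(O[Si](C)(C)C(C)(C)C)c(OC)c1 | intermediate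
30 | (S)-4-benzyloxazolidin-2-one | O=C1N[C@@H](Cc2ccccc2)CO1 | starting material
31 | mixed pivalic anhydride of 29 | COC(=O)c1cc(CC(=O)OC(=O)C(C)(C)C)c(O[Si](C)(C)C(C)(C)C)c(OC)c1 | intermediate
32 | N-arylacetyl (4S)-4-benzyloxazolidinone | COC(=O)c1cc(CC(=O)N2C(=O)OC[C@@H]2Cc2ccccc2)c(O[Si](C)(C)C(C)(C)C)c(OC)c1 | intermediate
33 | (2R,3S)-anti aldol adduct, TMS ether | COc1cc([C@@H](O[Si](C)(C)C)[C@H](C(=O)N2C(=O)OC[C@@H]2Cc2ccccc2)c2cc(C(=O)OC)cc(OC)c2O[Si](C)(C)C(C)(C)C)ccc1O[Si](C(C)C)(C(C)C)C(C)C | intermediate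
34 | primary alcohol with secondary TMS ether | COc1cc([C@@H](O[Si](C)(C)C)[C@H](CO)c2cc(C(=O)OC)cc(OC)c2O[Si](C)(C)C(C)(C)C)ccc1O[Si](C(C)C)(C(C)C)C(C)C | intermediate
35 | (1S,2S)-1,3-diol | COc1cc([C@@H](O)[C@H](CO)c2cc(C(=O)OC)cc(OC)c2O[Si](C)(C)C(C)(C)C)ccc1O[Si](C(C)C)(C(C)C)C(C)C | intermediate
36 | (1S,2S)-bis-TBS ether, aryl methyl ester | COc1cc([C@@H](O[Si](C)(C)C(C)(C)C)[C@H](CO[Si](C)(C)C(C)(C)C)c2cc(C(=O)OC)cc(OC)c2O[Si](C)(C)C(C)(C)C)ccc1O[Si](C(C)C)(C(C)C)C(C)C | intermediate
37 | benzylic alcohol from 36 | COc1cc([C@@H](O[Si](C)(C)C(C)(C)C)[C@H](CO[Si](C)(C)C(C)(C)C)c2cc(CO)cc(OC)c2O[Si](C)(C)C(C)(C)C)ccc1O[Si](C(C)C)(C(C)C)C(C)C | intermediate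
38 | benzylic bromide from 37 | COc1cc([C@@H](O[Si](C)(C)C(C)(C)C)[C@H](CO[Si](C)(C)C(C)(C)C)c2cc(CBr)cc(OC)c2O[Si](C)(C)C(C)(C)C)ccc1O[Si](C(C)C)(C(C)C)C(C)C | intermediate
39 | hexasilyl-protected (3R,4R)-lactone | COc1cc([C@@H](O[Si](C)(C)C(C)(C)C)[C@H](CO[Si](C)(C)C(C)(C)C)c2cc(C[C@H]3C(=O)OC[C@@H]3Cc3cc(OC)c4c(c3)[C@H](CO[Si](C(C)C)(C(C)C)C(C)C)[C@@H](c3ccc(O[Si](C(C)C)(C(C)C)C(C)C)c(OC)c3)O4)cc(OC)c2O[Si](C)(C)C(C)(C)C)ccc1O[Si](C(C)C)(C(C)C)C(C)C | intermediate
40 | CNP0186558.2 | COc1cc([C@@H](O)[C@H](CO)c2cc(C[C@H]3C(=O)OC[C@@H]3Cc3cc(OC)c4c(c3)[C@H](CO)[C@@H](c3ccc(O)c(OC)c3)O4)cc(OC)c2O)ccc1O | target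

**Step count and risks**

Total steps: 29. Longest linear sequence: 17 steps (steps 1–3, 6–17, 28, 29).

Most likely to fail:

1. Step 11. The carbene may show insufficient enantiofacial or cis/trans control on this heavily oxygenated substrate, or be diverted to oxonium ylide formation with benzyl shift or to dimerisation. The fallback moves the stereocontrol from the catalyst to a covalently bound auxiliary whose diastereomeric products can be separated; it sets out from 12 and returns at 17. Acid 12 is esterified (EDC·HCl, DMAP, CH2Cl2) with (S)-2-hydroxy-1-(pyrrolidin-1-yl)propan-1-one to the lactamide ester F1. Diazo transfer (p-ABSA, DBU) gives the diazo ester F2. Decomposition with Rh2(DOSP)4 (dirhodium tetrakis[N-(4-dodecylbenzenesulfonyl)prolinate]) followed by DBU equilibration gives trans-dihydrobenzofurans as diastereomers, from which the (2S,3S) lactamide ester F3 is separated by chromatography (the catalyst enantiomer is chosen to match the lactamide). LiBH4 in THF then reduces the ester and releases the auxiliary to give 17.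

2. Step 23. The α-aryl imide may give poor anti/syn or facial selectivity, or the α-aryl aldolate may revert by retro-aldol before it is silylated. The fallback uses a boron syn aldol and inverts the carbinol centre; it sets out from 29 and returns at 36. Acid 29 is attached (PivCl, Et3N, LiCl) to (R)-4-benzyloxazolidin-2-one to give the imide F4. Enolisation with Bu2BOTf and i-Pr2NEt and addition of aldehyde 2 gives the (2R,3R) syn aldol adduct F5. LiBH4 gives the (1R,2S) diol F6, and TBSCl with imidazole at 0 °C silylates only the primary alcohol to give the mono-TBS ether F7. A Mitsunobu reaction (4-nitrobenzoic acid, PPh3, DIAD, toluene, 0 °C) inverts the benzylic carbinol to the (1S) 4-nitrobenzoate F8. Brief methanolysis (K2CO3, MeOH, 0 °C) frees the (1S,2S) secondary alcohol F9, and excess TBSOTf with 2,6-lutidine silylates it, together with any phenol bared in the methanolysis, to give 36.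

3. Step 17. On this large substrate the acceptor carbene may insert with poor site selectivity or diastereoselectivity, or attack the electron-rich arene. The fallback builds the lactone by auxiliary-controlled alkylation; it sets out from 19 and returns at 23. Alcohol 19 is oxidised (TEMPO, PhI(OAc)2, MeCN/H2O) to the propanoic acid F10, which is attached (PivCl, Et3N, LiCl) to (S)-4-benzyloxazolidin-2-one to give the imide F11. The sodium enolate (NaN(SiMe3)2, THF, −78 °C) is alkylated with tert-butyl bromoacetate anti to the benzyl group of the auxiliary to give the (2R) succinate derivative F12. LiBH4 cleaves the imide to the hydroxy tert-butyl ester F13, and catalytic p-toluenesulfonic acid in warm toluene closes it to lactone 23.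

**Further compounds**

F1 | step 11 | (2S)-1-oxo-1-(pyrrolidin-1-yl)propan-2-yl ester of acid 12 | C[C@H](OC(=O)Cc1cc(CCCO[Si](C)(C)C(C)(C)C)cc(OC)c1OCc1ccc(O[Si](C(C)C)(C(C)C)C(C)C)c(OC)c1)C(=O)N1CCCC1
F2 | step 11 | diazo derivative of F1 | C[C@H](OC(=O)C(=[N+]=[N-])c1cc(CCCO[Si](C)(C)C(C)(C)C)cc(OC)c1OCc1ccc(O[Si](C(C)C)(C(C)C)C(C)C)c(OC)c1)C(=O)N1CCCC1
F3 | step 11 | (2S,3S)-trans-dihydrobenzofuran-3-carboxylate of the (S)-lactamide | CC(C)(C)[Si](C)(C)OCCCc1cc(OC)c2c(c1)[C@H](C(=O)O[C@@H](C)C(=O)N1CCCC1)[C@@H](c1ccc(O[Si](C(C)C)(C(C)C)C(C)C)c(OC)c1)O2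
F4 | step 23 | N-arylacetyl (4R)-4-benzyloxazolidinone from 29 | COC(=O)c1cc(CC(=O)N2C(=O)OC[C@H]2Cc2ccccc2)c(O[Si](C)(C)C(C)(C)C)c(OC)c1
F5 | step 23 | (2R,3R)-syn aldol adduct on the (4R) auxiliary | COc1cc([C@H](O)[C@H](C(=O)N2C(=O)OC[C@H]2Cc2ccccc2)c2cc(C(=O)OC)cc(OC)c2O[Si](C)(C)C(C)(C)C)ccc1O[Si](C(C)C)(C(C)C)C(C)C
F6 | step 23 | (1R,2S)-1,3-diol | COc1cc([C@H](O)[C@H](CO)c2cc(C(=O)OC)cc(OC)c2O[Si](C)(C)C(C)(C)C)ccc1O[Si](C(C)C)(C(C)C)C(C)C
F7 | step 23 | (1R,2S)-diol, primary TBS ether | COc1cc([C@H](O)[C@H](CO[Si](C)(C)C(C)(C)C)c2cc(C(=O)OC)cc(OC)c2O[Si](C)(C)C(C)(C)C)ccc1O[Si](C(C)C)(C(C)C)C(C)C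
F8 | step 23 | (1S,2S) 4-nitrobenzoate | COc1cc([C@@H](OC(=O)c3ccc(cc3)[N+](=O)[O-])[C@H](CO[Si](C)(C)C(C)(C)C)c2cc(C(=O)OC)cc(OC)c2O[Si](C)(C)C(C)(C)C)ccc1O[Si](C(C)C)(C(C)C)C(C)C
F9 | step 23 | (1S,2S) secondary alcohol, primary TBS ether | COc1cc([C@@H](O)[C@H](CO[Si](C)(C)C(C)(C)C)c2cc(C(=O)OC)cc(OC)c2O[Si](C)(C)C(C)(C)C)ccc1O[Si](C(C)C)(C(C)C)C(C)C
F10 | step 17 | 3-(dihydrobenzofuran-5-yl)propanoic acid from 19 | OC(=O)CCc1cc(OC)c2c(c1)[C@H](CO[Si](C(C)C)(C(C)C)C(C)C)[C@@H](c1ccc(O[Si](C(C)C)(C(C)C)C(C)C)c(OC)c1)O2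
F11 | step 17 | N-(3-arylpropanoyl) (4S)-4-benzyloxazolidinone | O=C(CCc1cc(OC)c2c(c1)[C@H](CO[Si](C(C)C)(C(C)C)C(C)C)[C@@H](c1ccc(O[Si](C(C)C)(C(C)C)C(C)C)c(OC)c1)O2)N1C(=O)OC[C@@H]1Cc1ccccc1
F12 | step 17 | (2R)-2-(arylmethyl)succinate, tert-butyl ester and (4S) imide | CC(C)(C)OC(=O)C[C@@H](Cc1cc(OC)c2c(c1)[C@H](CO[Si](C(C)C)(C(C)C)C(C)C)[C@@H](c1ccc(O[Si](C(C)C)(C(C)C)C(C)C)c(OC)c1)O2)C(=O)N1C(=O)OC[C@@H]1Cc1ccccc1
F13 | step 17 | tert-butyl (3R)-3-(arylmethyl)-4-hydroxybutanoate | CC(C)(C)OC(=O)C[C@@H](Cc1cc(OC)c2c(c1)[C@H](CO[Si](C(C)C)(C(C)C)C(C)C)[C@@H](c1ccc(O[Si](C(C)C)(C(C)C)C(C)C)c(OC)c1)O2)CO
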